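The ten-membered carbocycle (C1–C10, briarane numbering) is disconnected at C4–C5: the only sp3–sp2 ring bond flanked by no stereocentre, lying between the C3–C4 ethylene and the trisubstituted C5=C6 alkene that carries C16. One operation, 9-BBN hydroboration of a terminal C3=C4 vinyl group followed by intramolecular B-alkyl Suzuki–Miyaura coupling with a (Z)-C5 alkenyl iodide, forms C4–C5 and closes the ring while leaving all eight stereocentres untouched. The precursor is the complete seco compound: ring A (C1, C10–C14) bearing the C2 vinyl carbinol acetate and 14-acetate, the C7–O–C19 γ-lactone, a C8/C9 acetonide and a C16 silyl ether.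

Key step: step 31

Remark 1: briarane numbering is used throughout (ring C1–C10; C15 on C1, C16 on C5, C17–C18 = CH–CH3 of the lactone, C19 = lactone C=O, C20 on C11); complex intermediates are named by these locants and their SMILES fixes the configuration.
Remark 2: enolates, alkoxides and acetylides made by deprotonation are treated as the reactive form of the numbered reactant; adducts that are transformed further in the same flask are numbered as non-isolated intermediates.
Remark 3: seco-iodide 40 and macrocycle 42 carry the configuration of 45 at all eight stereocentres and iodine cis to C7, so no structural correction is needed.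

**Ring A (steps 1–16)**

Step 1
Reactants: 1 2,2-dimethoxyacetaldehyde; 2 ethyl 2-(triphenyl-λ5-phosphanylidene)propanoate
Product: 3 ethyl (2E)-4,4-dimethoxy-2-methylbut-2-enoate
Conditions: CH2Cl2, rt → 40 °C
Reagents that add atoms: none
Why: Wittig olefination with a stabilised α-methyl ylide is E-selective, so the ester ends trans to the acetal carbon.

Step 2
Reactants: 3 ethyl (2E)-4,4-dimethoxy-2-methylbut-2-enoate
Product: 4 (2E)-4,4-dimethoxy-2-methylbut-2-en-1-ol
Conditions: DIBAL-H (2.2 equiv), CH2Cl2, −78 °C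
Reagents that add atoms: none
Why: DIBAL-H 1,2-reduction of the enoate should give the allylic alcohol without touching the acetal or the alkene geometry.

Step 3
Reactants: 5 ethyl (3R)-4-chloro-3-hydroxybutanoate
Product: 6 ethyl 2-[(2R)-oxiran-2-yl]acetate
Conditions: Ag2O, MeCN, 60 °C
Reagents that add atoms: none
Why: Silver(I)-assisted intramolecular Williamson etherification closes the epoxide under non-basic conditions, so the ester is not isomerised and the carbinol centre (future C14) is untouched.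

Step 4
Reactants: 6 ethyl 2-[(2R)-oxiran-2-yl]acetate; 7 vinylmagnesium bromide
Product: 8 ethyl (3S)-3-hydroxyhex-5-enoate
Conditions: 7 (1.3 equiv), CuI (10 mol%), THF, −40 °C
Reagents that add atoms: none
Why: Copper-catalysed Grignard opening of the terminal epoxide at CH2 outpaces ester addition and carries the pool stereocentre through unchanged (the descriptor changes by priority only).

Step 5
Reactants: 8 ethyl (3S)-3-hydroxyhex-5-enoate; 4 (2E)-4,4-dimethoxy-2-methylbut-2-en-1-ol
Product: 9 (2E)-4,4-dimethoxy-2-methylbut-2-en-1-yl (3S)-3-hydroxyhex-5-enoate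
Conditions: 1,3-dichlorotetrabutyldistannoxane (5 mol%), toluene, 110 °C, −EtOH
Reagents that add atoms: none
Why: Neutral tin-catalysed transesterification, driven by removal of ethanol, tolerates the free β-hydroxyl and the acetal.

Step 6
Reactants: 9 (2E)-4,4-dimethoxy-2-methylbut-2-en-1-yl (3S)-3-hydroxyhex-5-enoate
Product: 10 (2S,3S)-2-[(2R)-1,1-dimethoxy-3-methylbut-3-en-2-yl]-3-hydroxyhex-5-enoic acid
Conditions: LDA (2.3 equiv), THF, −78 → 23 → 45 °C; cold dil. HCl to pH 4
Reagents that add atoms: none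
Why: Dianionic Ireland–Claisen rearrangement: the lithium chelate fixes the enolate geometry, the allyl unit adds to the face remote from the C14 allyl chain through a chair with the E-substituent (C9) equatorial, which sets C10 as in the target and gives the 2,3-anti acid.

Step 7
Reactants: 10 (2S,3S)-2-[(2R)-1,1-dimethoxy-3-methylbut-3-en-2-yl]-3-hydroxyhex-5-enoic acid
Product: 11 methyl (2S,3S)-2-[(2R)-1,1-dimethoxy-3-methylbut-3-en-2-yl]-3-hydroxyhex-5-enoate
Conditions: TMSCHN2, MeOH–toluene, 0 °C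
Reagents that add atoms: trimethylsilyldiazomethane, C[Si](C)(C)C=[N+]=[N-]
Why: O-Methylation of the acid with the diazomethane surrogate is neutral and leaves acetal, alcohol and both stereocentres intact.

Step 8
Reactants: 11 methyl (2S,3S)-2-[(2R)-1,1-dimethoxy-3-methylbut-3-en-2-yl]-3-hydroxyhex-5-enoate
Product: 12 methyl (2R,3S)-2-[(2S)-1,1-dimethoxy-3-methylbut-3-en-2-yl]-3-hydroxy-2-methylhex-5-enoate
Conditions: LDA (2.3 equiv), THF, −78 → −20 °C; MeI, DMPU, −78 → 0 °C
Reagents that add atoms: iodomethane, CI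
Why: Fráter–Seebach alkylation: the chelated alkoxide–enolate is methylated on the face opposite the C14 allyl chain, so C15 ends anti to O14 (trans on the future ring, cis to C9) and the C1 quaternary centre is set.

Step 9
Reactants: 12 methyl (2R,3S)-2-[(2S)-1,1-dimethoxy-3-methylbut-3-en-2-yl]-3-hydroxy-2-methylhex-5-enoate
Product: 13 methyl (1R,2S,6S)-2-(dimethoxymethyl)-6-hydroxy-1,3-dimethylcyclohex-3-ene-1-carboxylate
Conditions: [RuCl2(=CHPh)(H2IMes)(PCy3)] (3 mol%), CH2Cl2, 40 °C
Reagents that add atoms: none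
Why: Ring-closing metathesis of the isopropenyl and allyl groups gives the trisubstituted C11=C12 alkene in a strain-free cyclohexene and involves no stereocentre.

Step 10
Reactants: 13 methyl (1R,2S,6S)-2-(dimethoxymethyl)-6-hydroxy-1,3-dimethylcyclohex-3-ene-1-carboxylate
Product: 14 (1S,5S,6S)-5-(dimethoxymethyl)-6-(hydroxymethyl)-4,6-dimethylcyclohex-3-en-1-ol
Conditions: LiAlH4, THF, 0 °C → rt
Reagents that add atoms: none
Why: Hydride reduction with LiAlH4 converts the hindered neopentyl ester into the C2 primary alcohol while acetal and alkene are inert.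

Step 11
Reactants: 14 (1S,5S,6S)-5-(dimethoxymethyl)-6-(hydroxymethyl)-4,6-dimethylcyclohex-3-en-1-ol
Product: 15 (1R,2S,6S)-2-(dimethoxymethyl)-6-hydroxy-1,3-dimethylcyclohex-3-ene-1-carbaldehyde
Conditions: TEMPO (10 mol%), PhI(OAc)2 (1.1 equiv), CH2Cl2, rt
Reagents that add atoms: none
Why: Oxoammonium (TEMPO) oxidation is selective for the primary alcohol and stops at the non-enolisable aldehyde.

Step 12
Reactants: 15 (1R,2S,6S)-2-(dimethoxymethyl)-6-hydroxy-1,3-dimethylcyclohex-3-ene-1-carbaldehyde; 7 vinylmagnesium bromide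
Product: 16 C2-epimeric vinyl carbinols (ring-A 2,14-diol)
Conditions: 7 (3 equiv), THF, −78 °C
Reagents that add atoms: none
Why: Grignard 1,2-addition brings in C3=C4; the C2 ratio (chelation should favour the 1,3-anti epimer) is irrelevant because the next step erases the centre.

Step 13
Reactants: 16 C2-epimeric vinyl carbinols
Product: 17 1-[(1R,2S,6S)-2-(dimethoxymethyl)-6-hydroxy-1,3-dimethylcyclohex-3-en-1-yl]prop-2-en-1-one
Conditions: MnO2 (excess), CH2Cl2, rt
Reagents that add atoms: none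
Why: Allylic oxidation with MnO2 converts only the vinyl carbinol, leaving the C14 hydroxyl free to direct the reduction.

Step 14
Reactants: 17 1-[(1R,2S,6S)-2-(dimethoxymethyl)-6-hydroxy-1,3-dimethylcyclohex-3-en-1-yl]prop-2-en-1-one
Product: 19 (1S,5S,6R)-5-(dimethoxymethyl)-6-[(1R)-1-hydroxyprop-2-en-1-yl]-4,6-dimethylcyclohex-3-en-1-ol, via diethylboryl chelate 18 (not isolated)
Conditions: Et2BOMe (1.1 equiv), THF–MeOH (4:1), −78 °C; NaBH4, −78 °C; MeOH co-evaporation
Reagents that add atoms: none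
Why: Narasaka–Prasad reduction: borohydride attacks the convex face of the six-membered boron chelate between O14 and the C2 carbonyl, which gives the 1,3-syn diol, i.e. C2 as in the target, with boron activation favouring 1,2- over 1,4-reduction.

Step 15
Reactants: 19 ring-A syn-2,14-diol
Product: 20 2,14-bis-O-(4-methoxybenzyl) ring-A dimethyl acetal
Conditions: NaH (2.5 equiv), PMBCl (2.5 equiv), Bu4NI (cat.), DMF, 0 °C → rt
Reagents that add atoms: 4-methoxybenzyl chloride, COc1ccc(CCl)cc1
Why: Williamson etherification of both alkoxides installs ethers that survive organolithium, aluminium amide and hydride steps and can later be removed oxidatively beside acetonide and silyl ether.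

Step 16
Reactants: 20 2,14-bis-O-PMB ring-A dimethyl acetal
Product: 21 2,14-bis-O-PMB ring-A C9 aldehyde
Conditions: PPTS (0.2 equiv), acetone–H2O (10:1), 40 °C
Reagents that add atoms: water, O
Why: Mild acid-catalysed acetal hydrolysis frees the C9 aldehyde; brief buffered conditions avoid migration of the β,γ-alkene, and C10 already has the less strained configuration (C9 trans to C2 and O14).

**C8/C17 nucleophile from malate (steps 17–19)**

Step 17
Reactants: 22 dimethyl (S)-malate
Product: 23 dimethyl (2S,3R)-2-hydroxy-3-methylbutanedioate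
Conditions: LDA (2.2 equiv), THF, −78 → −20 °C; MeI, −78 → 0 °C
Reagents that add atoms: iodomethane, CI
Why: Fráter–Seebach alkylation of the chelated malate dianion gives the anti (2S,3R) product, which sets C17 and carries C8 from the chiral pool.

Step 18
Reactants: 23 dimethyl (2S,3R)-2-hydroxy-3-methylbutanedioate
Product: 24 (2S,3R)-2-hydroxy-3-methylbutanedioic acid
Conditions: KOH (2.5 equiv), MeOH–H2O, 0 °C → rt; HCl
Reagents that add atoms: water, O
Why: Saponification gives the diacid, and neither stereocentre should epimerise as the dicarboxylate at room temperature.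

Step 19
Reactants: 24 (2S,3R)-2-hydroxy-3-methylbutanedioic acid
Product: 25 (2R)-2-[(2S,4S)-2-tert-butyl-5-oxo-1,3-dioxolan-4-yl]propanoic acid
Conditions: t-BuCHO, TsOH (cat.), H2SO4 (cat.), pentane, reflux (Dean–Stark); crystallisation
Reagents that add atoms: pivalaldehyde, CC(C)(C)C=O
Why: Acid-catalysed acetalisation of the α-hydroxy acid gives the five-membered dioxolanone as the cis isomer, storing the C8 configuration in the acetal centre (self-regeneration of stereocentres).

**Fragment union and seco chain (steps 20–30)**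

Step 20
Reactants: 21 2,14-bis-O-PMB ring-A C9 aldehyde; 25 (2R)-2-[(2S,4S)-2-tert-butyl-5-oxo-1,3-dioxolan-4-yl]propanoic acid
Product: 28 C9-O-TES aldol acid, via dilithium aldolate 26 (not isolated), via bis-triethylsilyl adduct 27 (not isolated)
Conditions: 25, LiHMDS (2.1 equiv), THF, −78 °C; 21, −78 °C; TESOTf (2.4 equiv), −78 → −40 °C; aqueous work-up at pH 5
Reagents that add atoms: triethylsilyl trifluoromethanesulfonate, CC[Si](CC)(CC)OS(=O)(=O)C(F)(F)F
Why: Aldol addition of the dioxolanone enolate (C19 masked as lithium carboxylate): attack anti to tert-butyl forms C8 with retention, a Zimmerman–Traxler chair with the ring-fixed enolate places C17 syn and O8 anti to the new C9–O bond as required, and in situ silylation blocks retro-aldol and lactonisation.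

Step 21
Reactants: 28 C9-O-TES aldol acid
Product: 29 C9-O-TES aldol tert-butyl ester
Conditions: tert-butyl 2,2,2-trichloroacetimidate (2 equiv), cyclohexane–CH2Cl2, rt
Reagents that add atoms: tert-butyl 2,2,2-trichloroacetimidate, CC(C)(C)OC(=N)C(Cl)(Cl)Cl
Why: Esterification with the trichloroacetimidate (the acid itself is the proton source) gives a tert-butyl ester that is inert to the aluminium amide and acetylide used next and too hindered to be attacked by O9.

Step 22
Reactants: 29 C9-O-TES aldol tert-butyl ester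
Product: 30 C7 Weinreb amide (8-OH, 9-OTES)
Conditions: MeNHOMe·HCl, AlMe3 (3 equiv each), CH2Cl2, 0 → 35 °C
Reagents that add atoms: N,O-dimethylhydroxylamine hydrochloride, CNOC.Cl
Why: Aluminium-amide aminolysis of the activated acylal carbonyl opens the dioxolanone to the Weinreb amide with loss of pivalaldehyde and without touching C8 or the tert-butyl ester.

Step 23
Reactants: 30 C7 Weinreb amide (8-OH, 9-OTES)
Product: 32 C8/C9 acetonide Weinreb amide, via diol amide 31 (not isolated)
Conditions: CSA (10 mol%), MeOH (5 equiv), 2,2-dimethoxypropane–CH2Cl2, 0 °C → rt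
Reagents that add atoms: 2,2-dimethoxypropane, COC(C)(C)OC
Why: Acid-catalysed silyl ether methanolysis and ketalisation should trap the C8/C9 diol as the cis-fused dioxolane faster than O9 can lactonise onto the tert-butyl ester.

Step 24
Reactants: 33 propargyl alcohol
Product: 34 tert-butyldimethyl(prop-2-yn-1-yloxy)silane
Conditions: TBSCl, imidazole, CH2Cl2, 0 °C → rt
Reagents that add atoms: tert-butyldimethylsilyl chloride, CC(C)(C)[Si](C)(C)Cl
Why: Imidazole-promoted silyl ether formation on the primary alcohol.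

Step 25
Reactants: 32 C8/C9 acetonide Weinreb amide; 34 tert-butyldimethyl(prop-2-yn-1-yloxy)silane
Product: 35 C7 ynone
Conditions: 34, n-BuLi, THF, −78 °C; 32, −78 → −20 °C
Reagents that add atoms: none
Why: Acyl substitution of the Weinreb amide by the lithium acetylide stops at the ketone through the chelated tetrahedral intermediate, the tert-butyl ester being too hindered to compete.

Step 26
Reactants: 35 C7 ynone
Product: 36 (Z)-C5-iodo enone
Conditions: NaI (2 equiv), AcOH (4 equiv), MeCN, 0 °C → rt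
Reagents that add atoms: sodium iodide, [Na+].[I-]
Why: Conjugate addition of iodide to the ynone and kinetic protonation of the allenolate give net anti-hydroiodination, i.e. the (Z)-β-iodoenone with iodine on C5 cis to C7.

Step 27
Reactants: 36 (Z)-C5-iodo enone
Product: 37 C7 allylic alcohol
Conditions: Zn(BH4)2, Et2O, −30 °C
Reagents that add atoms: none
Why: Chelation-controlled (Cram-chelate) 1,2-reduction: zinc bridges the C7 carbonyl and O8, and hydride enters from the C17 side because the other face is covered by ring A, which sits cis to C7 on the dioxolane, giving C7 as in the target.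

Step 28
Reactants: 37 C7 allylic alcohol
Product: 38 seco lactone 2,14-bis-PMB ether
Conditions: t-BuOK (0.2 equiv), THF, −20 → 0 °C
Reagents that add atoms: none
Why: Alkoxide-catalysed intramolecular transesterification (5-exo-trig) closes the γ-lactone with loss of tert-butoxide, which carries the chain; C17 keeps its preferred configuration with the methyl anti to C9.

Step 29
Reactants: 38 seco lactone 2,14-bis-PMB ether
Product: 39 seco lactone 2,14-diol
Conditions: DDQ (3 equiv), CH2Cl2–pH 7 buffer (10:1), 0 °C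
Reagents that add atoms: none
Why: Oxidative PMB ether cleavage by DDQ spares vinyl iodide, acetonide, silyl ether and lactone.

Step 30
Reactants: 39 seco lactone 2,14-diol
Product: 40 seco C5 alkenyl iodide 2,14-diacetate (cyclisation precursor)
Conditions: Ac2O, DMAP, Et3N, CH2Cl2, rt
Reagents that add atoms: acetic anhydride, CC(=O)OC(C)=O
Why: DMAP-catalysed acetylation of the two hindered secondary alcohols gives the cyclisation precursor.

**Ring closure and endgame (steps 31–34)**

Step 31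
Reactants: 40 seco C5 alkenyl iodide 2,14-diacetate
Product: 42 ten-membered carbocycle (C8/C9 acetonide; C16 OTBS; 2,14-diacetate), via B-alkyl-9-BBN borane 41 (not isolated)
Conditions: 9-BBN-H (2.5 equiv), THF, rt; then syringe-pump addition to Pd(dppf)Cl2 (20 mol%), AsPh3 (40 mol%), K3PO4 (3 M aq.), DMF–THF, 40 °C, final concentration ≤2 mM
Reagents that add atoms: none
Why: 9-BBN adds anti-Markovnikov to the only monosubstituted alkene (C3=C4) and places boron on C4 (41); Pd(0) then inserts into the C5–I bond with retention, the base-activated borate transfers C4 to palladium with retention, and reductive elimination forges C4–C5. The closest known reaction type is the intramolecular B-alkyl Suzuki–Miyaura macrocyclisation. The ten-membered carbocycle (C1–C10) closes by C(sp3)–C(sp2) reductive elimination from an eleven-membered alkyl(alkenyl)palladacycle, the C5=C6 alkene ending endocyclic with C4 cis to C7. No stereocentre is formed, so only chemoselectivity and ring strain matter. Chemoselectivity rests on 9-BBN ignoring the two trisubstituted alkenes, on the silyl (not acyl) group at C16, which prevents Pd(0) ionisation of an allylic ester, and on the preset iodide geometry; ring closure over oligomerisation is secured by slow addition at high dilution and aided by the cis-fused C8/C9 acetonide, which holds C7 and C10 on the same side of the C8–C9 bond.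

Step 32
Reactants: 42 ten-membered carbocycle (C16 OTBS)
Product: 43 C16 allylic alcohol
Conditions: HF·pyridine, pyridine–THF, 0 °C
Reagents that add atoms: none
Why: Buffered fluoride cleavage of the primary allylic silyl ether spares acetates, lactone and acetonide.

Step 33
Reactants: 43 C16 allylic alcohol
Product: 44 2,14,16-triacetate 8,9-acetonide
Conditions: Ac2O, pyridine, DMAP (cat.), 0 °C → rt
Reagents that add atoms: acetic anhydride, CC(=O)OC(C)=O
Why: Acetylation of the unhindered primary allylic alcohol.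

Step 34
Reactants: 44 2,14,16-triacetate 8,9-acetonide
Product: 45 CNP0322315.2
Conditions: TFA–H2O–CH2Cl2 (2:1:10), 0 °C → rt
Reagents that add atoms: none
Why: Acid-catalysed hydrolysis of the isopropylidene ketal frees the 8,9-diol, the acetates and the γ-lactone being stable to brief aqueous acid.

**Compound list**

1 | 2,2-dimethoxyacetaldehyde | COC(OC)C=O | starting material
2 | ethyl 2-(triphenyl-λ5-phosphanylidene)propanoate | CCOC(=O)C(C)=P(c1ccccc1)(c1ccccc1)c1ccccc1 | starting material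
3 | ethyl (2E)-4,4-dimethoxy-2-methylbut-2-enoate | CCOC(=O)/C(C)=C/C(OC)OC | intermediate
4 | (2E)-4,4-dimethoxy-2-methylbut-2-en-1-ol | OC/C(C)=C/C(OC)OC | intermediate
5 | ethyl (3R)-4-chloro-3-hydroxybutanoate | CCOC(=O)C[C@@H](O)CCl | starting material
6 | ethyl 2-[(2R)-oxiran-2-yl]acetate | CCOC(=O)C[C@@H]1CO1 | intermediate
7 | vinylmagnesium bromide | C=C[Mg]Br | starting material
8 | ethyl (3S)-3-hydroxyhex-5-enoate | CCOC(=O)C[C@@H](O)CC=C | intermediate
9 | (2E)-4,4-dimethoxy-2-methylbut-2-en-1-yl (3S)-3-hydroxyhex-5-enoate | COC(OC)/C=C(\C)/COC(=O)C[C@@H](O)CC=C | intermediate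
10 | (2S,3S)-2-[(2R)-1,1-dimethoxy-3-methylbut-3-en-2-yl]-3-hydroxyhex-5-enoic acid | COC(OC)[C@H]([C@H](C(=O)O)[C@@H](O)CC=C)C(C)=C | intermediate
11 | methyl (2S,3S)-2-[(2R)-1,1-dimethoxy-3-methylbut-3-en-2-yl]-3-hydroxyhex-5-enoate | COC(OC)[C@H]([C@H](C(=O)OC)[C@@H](O)CC=C)C(C)=C | intermediate
12 | methyl (2R,3S)-2-[(2S)-1,1-dimethoxy-3-methylbut-3-en-2-yl]-3-hydroxy-2-methylhex-5-enoate | COC(OC)[C@H]([C@@](C)(C(=O)OC)[C@@H](O)CC=C)C(C)=C | intermediate
13 | methyl (1R,2S,6S)-2-(dimethoxymethyl)-6-hydroxy-1,3-dimethylcyclohex-3-ene-1-carboxylate | COC(OC)[C@H]1C(C)=CC[C@H](O)[C@]1(C)C(=O)OC | intermediate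
14 | (1S,5S,6S)-5-(dimethoxymethyl)-6-(hydroxymethyl)-4,6-dimethylcyclohex-3-en-1-ol | COC(OC)[C@H]1C(C)=CC[C@H](O)[C@]1(C)CO | intermediate
15 | (1R,2S,6S)-2-(dimethoxymethyl)-6-hydroxy-1,3-dimethylcyclohex-3-ene-1-carbaldehyde | COC(OC)[C@H]1C(C)=CC[C@H](O)[C@]1(C)C=O | intermediate
16 | (1S,5S,6R)-5-(dimethoxymethyl)-6-(1-hydroxyprop-2-en-1-yl)-4,6-dimethylcyclohex-3-en-1-ol, both carbinol (C2) epimers | COC(OC)[C@H]1C(C)=CC[C@H](O)[C@]1(C)C(O)C=C | intermediate
17 | 1-[(1R,2S,6S)-2-(dimethoxymethyl)-6-hydroxy-1,3-dimethylcyclohex-3-en-1-yl]prop-2-en-1-one | COC(OC)[C@H]1C(C)=CC[C@H](O)[C@]1(C)C(=O)C=C | intermediate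
18 | O14-diethylboryl derivative (boron chelate) of 17 | COC(OC)[C@H]1C(C)=CC[C@H](OB(CC)CC)[C@]1(C)C(=O)C=C | intermediate
19 | (1S,5S,6R)-5-(dimethoxymethyl)-6-[(1R)-1-hydroxyprop-2-en-1-yl]-4,6-dimethylcyclohex-3-en-1-ol (O2/O14 syn) | COC(OC)[C@H]1C(C)=CC[C@H](O)[C@]1(C)[C@H](O)C=C | intermediate
20 | (4S,5R,6S)-6-(dimethoxymethyl)-4-[(4-methoxyphenyl)methoxy]-5-{(1R)-1-[(4-methoxyphenyl)methoxy]prop-2-en-1-yl}-1,5-dimethylcyclohex-1-ene | COC(OC)[C@H]1C(C)=CC[C@H](OCc2ccc(OC)cc2)[C@]1(C)[C@H](OCc2ccc(OC)cc2)C=C | intermediate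
21 | (1S,5S,6R)-5-[(4-methoxyphenyl)methoxy]-6-{(1R)-1-[(4-methoxyphenyl)methoxy]prop-2-en-1-yl}-2,6-dimethylcyclohex-2-ene-1-carbaldehyde (ring-A C9 aldehyde) | O=C[C@H]1C(C)=CC[C@H](OCc2ccc(OC)cc2)[C@]1(C)[C@H](OCc2ccc(OC)cc2)C=C | intermediate
22 | dimethyl (S)-malate | COC(=O)C[C@H](O)C(=O)OC | starting material
23 | dimethyl (2S,3R)-2-hydroxy-3-methylbutanedioate | COC(=O)[C@H](C)[C@H](O)C(=O)OC | intermediate
24 | (2S,3R)-2-hydroxy-3-methylbutanedioic acid | OC(=O)[C@H](C)[C@H](O)C(=O)O | intermediate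
25 | (2R)-2-[(2S,4S)-2-tert-butyl-5-oxo-1,3-dioxolan-4-yl]propanoic acid (tert-butyl cis to the side chain) | OC(=O)[C@H](C)[C@@H]1O[C@H](C(C)(C)C)OC1=O | intermediate
26 | dilithium salt (C9 alkoxide, C19 carboxylate) of the aldol adduct of 25 and 21; C9 trans to tert-butyl on the dioxolanone, C8 and C9 as in 45 | [Li]OC(=O)[C@H](C)[C@]1([C@H](O[Li])[C@H]2C(C)=CC[C@H](OCc3ccc(OC)cc3)[C@]2(C)[C@H](OCc3ccc(OC)cc3)C=C)O[C@H](C(C)(C)C)OC1=O | intermediate
27 | C9-O-triethylsilyl ether, C19 triethylsilyl ester of the aldol adduct | CC[Si](CC)(CC)OC(=O)[C@H](C)[C@]1([C@H](O[Si](CC)(CC)CC)[C@H]2C(C)=CC[C@H](OCc3ccc(OC)cc3)[C@]2(C)[C@H](OCc3ccc(OC)cc3)C=C)O[C@H](C(C)(C)C)OC1=O | intermediate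
28 | C9-O-triethylsilyl aldol acid (dioxolanone at C7/O8, free C19 acid) | OC(=O)[C@H](C)[C@]1([C@H](O[Si](CC)(CC)CC)[C@H]2C(C)=CC[C@H](OCc3ccc(OC)cc3)[C@]2(C)[C@H](OCc3ccc(OC)cc3)C=C)O[C@H](C(C)(C)C)OC1=O | intermediate
29 | tert-butyl ester of 28 | CC(C)(C)OC(=O)[C@H](C)[C@]1([C@H](O[Si](CC)(CC)CC)[C@H]2C(C)=CC[C@H](OCc3ccc(OC)cc3)[C@]2(C)[C@H](OCc3ccc(OC)cc3)C=C)O[C@H](C(C)(C)C)OC1=O | intermediate
30 | C7 N-methoxy-N-methylamide with free tertiary 8-OH, 9-OTES and C19 tert-butyl ester | CC(C)(C)OC(=O)[C@H](C)[C@@](O)([C@H](O[Si](CC)(CC)CC)[C@H]1C(C)=CC[C@H](OCc2ccc(OC)cc2)[C@]1(C)[C@H](OCc2ccc(OC)cc2)C=C)C(=O)N(C)OC | intermediate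
31 | 8,9-diol of 30 | CC(C)(C)OC(=O)[C@H](C)[C@@](O)([C@H](O)[C@H]1C(C)=CC[C@H](OCc2ccc(OC)cc2)[C@]1(C)[C@H](OCc2ccc(OC)cc2)C=C)C(=O)N(C)OC | intermediate
32 | 8,9-O-isopropylidene C7 Weinreb amide (C7 and ring A cis on the dioxolane) | CC(C)(C)OC(=O)[C@H](C)[C@@]1(C(=O)N(C)OC)OC(C)(C)O[C@@H]1[C@H]2C(C)=CC[C@H](OCc3ccc(OC)cc3)[C@]2(C)[C@H](OCc3ccc(OC)cc3)C=C | intermediate
33 | propargyl alcohol | C#CCO | starting material
34 | tert-butyldimethyl(prop-2-yn-1-yloxy)silane | C#CCO[Si](C)(C)C(C)(C)C | intermediate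
35 | C7 ynone (C5≡C6, C16 OTBS) | CC(C)(C)OC(=O)[C@H](C)[C@@]1(C(=O)C#CCO[Si](C)(C)C(C)(C)C)OC(C)(C)O[C@@H]1[C@H]2C(C)=CC[C@H](OCc3ccc(OC)cc3)[C@]2(C)[C@H](OCc3ccc(OC)cc3)C=C | intermediate
36 | (5Z)-5-iodo-6-en-7-one (iodine cis to C7) | CC(C)(C)OC(=O)[C@H](C)[C@@]1(C(=O)/C=C(\I)CO[Si](C)(C)C(C)(C)C)OC(C)(C)O[C@@H]1[C@H]2C(C)=CC[C@H](OCc3ccc(OC)cc3)[C@]2(C)[C@H](OCc3ccc(OC)cc3)C=C | intermediate
37 | (5Z)-5-iodo-6-en-7-ol, C7 as in 45, C19 tert-butyl ester | CC(C)(C)OC(=O)[C@H](C)[C@@]1([C@@H](O)/C=C(\I)CO[Si](C)(C)C(C)(C)C)OC(C)(C)O[C@@H]1[C@H]2C(C)=CC[C@H](OCc3ccc(OC)cc3)[C@]2(C)[C@H](OCc3ccc(OC)cc3)C=C | intermediate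
38 | seco C7–O–C19 γ-lactone, 2,14-bis-PMB ether, 8,9-acetonide, C16 OTBS, (Z)-C5 iodide | I/C(CO[Si](C)(C)C(C)(C)C)=C\[C@@H]1OC(=O)[C@H](C)[C@@]1(OC(C)(C)O3)[C@H]3[C@H]2C(C)=CC[C@H](OCc4ccc(OC)cc4)[C@]2(C)[C@H](OCc4ccc(OC)cc4)C=C | intermediate
39 | seco lactone 2,14-diol | I/C(CO[Si](C)(C)C(C)(C)C)=C\[C@@H]1OC(=O)[C@H](C)[C@@]1(OC(C)(C)O3)[C@H]3[C@H]2C(C)=CC[C@H](O)[C@]2(C)[C@H](O)C=C | intermediate
40 | seco C5 alkenyl iodide: C2 vinyl carbinol acetate, 14-acetate, γ-lactone, 8,9-acetonide, C16 OTBS | I/C(CO[Si](C)(C)C(C)(C)C)=C\[C@@H]1OC(=O)[C@H](C)[C@@]1(OC(C)(C)O3)[C@H]3[C@H]2C(C)=CC[C@H](OC(C)=O)[C@]2(C)[C@H](OC(C)=O)C=C | intermediate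
41 | C4-(9-borabicyclo[3.3.1]nonan-9-yl) derivative of 40 | I/C(CO[Si](C)(C)C(C)(C)C)=C\[C@@H]1OC(=O)[C@H](C)[C@@]1(OC(C)(C)O3)[C@H]3[C@H]2C(C)=CC[C@H](OC(C)=O)[C@]2(C)[C@H](OC(C)=O)CCB4C5CCCC4CCC5 | intermediate
42 | cyclised briarane: ten-membered ring, 8,9-acetonide, C16 OTBS, 2,14-diacetate | CC(C)(C)[Si](C)(C)OC/C1=C/[C@@H]2OC(=O)[C@H](C)[C@@]2(OC(C)(C)O3)[C@H]3[C@H]2C(C)=CC[C@H](OC(C)=O)[C@]2(C)[C@H](OC(C)=O)CC1 | intermediate
43 | 16-hydroxy 2,14-diacetate 8,9-acetonide | OC/C1=C/[C@@H]2OC(=O)[C@H](C)[C@@]2(OC(C)(C)O3)[C@H]3[C@H]2C(C)=CC[C@H](OC(C)=O)[C@]2(C)[C@H](OC(C)=O)CC1 | intermediate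
44 | 2,14,16-triacetate 8,9-acetonide | CC(=O)OC/C1=C/[C@@H]2OC(=O)[C@H](C)[C@@]2(OC(C)(C)O3)[C@H]3[C@H]2C(C)=CC[C@H](OC(C)=O)[C@]2(C)[C@H](OC(C)=O)CC1 | intermediate
45 | CNP0322315.2, (1S,2R,5E,7S,8R,9R,10S,14S,17R)-2,14,16-triacetoxy-8,9-dihydroxybriara-5,11-dien-19,7-olide | CC(=O)OC/C1=C/[C@@H]2OC(=O)[C@H](C)[C@@]2(O)[C@H](O)[C@H]2C(C)=CC[C@H](OC(C)=O)[C@]2(C)[C@H](OC(C)=O)CC1 | target

**Step count and risk**

Total step count: 34. Longest linear sequence: 28 steps (from 5 through steps 3–16, 20–23 and 25–34).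

Steps most likely to fail:

1. Step 31. Oligomerisation, protodeboronation or β-hydride elimination of the alkylpalladium may outrun closure of the strained ten-membered ring. The fallback sets out from 40: hydroboration of the vinyl group with 9-BBN and oxidation with NaBO3 would give primary alcohol F1, and Appel iodination (I2, PPh3, imidazole) would give alkyl iodide F2. Zinc dust with LiCl in THF should insert selectively into the sp3 C–I bond to give alkylzinc iodide F3, which is closed onto the alkenyl iodide by Pd-catalysed intramolecular Negishi coupling at high dilution, coming back to the route at 42.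

2. Step 20. Retro-aldol and low conversion at the congested C8–C9 bond, enolisation of the aldehyde, or erosion of C9 selectivity in a mismatched pairing may occur.

3. Step 22. The bulky aluminium amide may fail to reach the neopentyl-type acylal carbonyl, and forcing would bring loss of the silyl ether and retro-aldol cleavage. The fallback sets out from 29: the lithium acetylide of 34 is added once to the dioxolanone carbonyl at −78 °C (the hemiketal alkoxide collapses with loss of pivalaldehyde only on work-up) to give α-hydroxy ynone F4. CSA/MeOH removes the silyl group to give diol ynone F5, which is ketalised in the same flask with 2,2-dimethoxypropane, coming back to the route at 35.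

Further compounds
F1 | step 31 | C4 primary alcohol from hydroboration–oxidation of 40 | I/C(CO[Si](C)(C)C(C)(C)C)=C\[C@@H]1OC(=O)[C@H](C)[C@@]1(OC(C)(C)O3)[C@H]3[C@H]2C(C)=CC[C@H](OC(C)=O)[C@]2(C)[C@H](OC(C)=O)CCO
F2 | step 31 | C4 alkyl iodide | I/C(CO[Si](C)(C)C(C)(C)C)=C\[C@@H]1OC(=O)[C@H](C)[C@@]1(OC(C)(C)O3)[C@H]3[C@H]2C(C)=CC[C@H](OC(C)=O)[C@]2(C)[C@H](OC(C)=O)CCI
F3 | step 31 | C4 alkylzinc iodide | I/C(CO[Si](C)(C)C(C)(C)C)=C\[C@@H]1OC(=O)[C@H](C)[C@@]1(OC(C)(C)O3)[C@H]3[C@H]2C(C)=CC[C@H](OC(C)=O)[C@]2(C)[C@H](OC(C)=O)CC[Zn]I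
F4 | step 22 | α-hydroxy ynone (8-OH, 9-OTES, C19 tert-butyl ester) | CC(C)(C)OC(=O)[C@H](C)[C@@](O)([C@H](O[Si](CC)(CC)CC)[C@H]1C(C)=CC[C@H](OCc2ccc(OC)cc2)[C@]1(C)[C@H](OCc2ccc(OC)cc2)C=C)C(=O)C#CCO[Si](C)(C)C(C)(C)C
F5 | step 22 | 8,9-diol ynone | CC(C)(C)OC(=O)[C@H](C)[C@@](O)([C@H](O)[C@H]1C(C)=CC[C@H](OCc2ccc(OC)cc2)[C@]1(C)[C@H](OCc2ccc(OC)cc2)C=C)C(=O)C#CCO[Si](C)(C)C(C)(C)C
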